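**Overview**
- Target 31 is cut back to aldehyde 25 (allylboration with boronate 28, then oxidation), and 25 to oxepanol 21 by silyl ether and acetate changes.
- Feature used: in the oxepane (O1, C2 with methyl and side chain, C3 with its oxygen O3, C4, C5, C6 with the alkylidene C8–C9, C7) the ring CH2 C7 can be the carbonyl carbon of a 2-alkyl (E)-enal. The stable geometry of that enal is the C6=C8 geometry of the target, and C7 lies within reach of both O1 and O3.
- Key disconnection: 21 ⇐ 6,8-dioxabicyclo[3.2.1]octane 20 (i-Bu2AlH cuts C7–O3) ⇐ dihydroxy enal 18. Ring order: the tetrahydropyran (C7–O3) and the dioxolane (C7–O1) close together as the bicycle, which already holds the seven-membered ring; the oxepane alone remains after the cut.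
- Enal 17 ⇐ aldehyde 15 + silyloxyacetaldehyde 16; anti-diol 12 ⇐ Shi epoxide 11 opened by water with inversion at C2; (E)-alkene 10 ⇐ alkyne 6 (methylalumination–iodination, Negishi coupling with 9); 6 ⇐ bromide 2 + butynyl Grignard reagent 4.

Key step: step 11

Remark: atom labels O1, C2–C9 and O3 are those of the target oxepane throughout (C8, C9 exocyclic). Lactol 19 (anomers) and alcohol 30 (carbinol epimers) are expected as mixtures at centres that are removed again. Compounds 1 and 9 are assumed to be purchased.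

**Step 1**
Reactants: 1 (S)-3-bromo-2-methylpropan-1-ol
Product: 2 (S)-(3-bromo-2-methylpropoxy)(tert-butyl)diphenylsilane
Conditions: TBDPSCl, imidazole, CH2Cl2, 0 °C → rt
Reagents that add atoms: tert-butyl(chloro)diphenylsilane, CC(C)(C)[Si](Cl)(c1ccccc1)c1ccccc1
Why: Imidazole-promoted O-silylation of a primary alcohol is fast and leaves the primary bromide and the stereocentre untouched.

**Step 2**
Reactants: 2 (S)-(3-bromo-2-methylpropoxy)(tert-butyl)diphenylsilane, 3 (4-bromobut-1-yn-1-yl)trimethylsilane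
Product: 5 (R)-tert-butyl{[2-methyl-7-(trimethylsilyl)hept-6-yn-1-yl]oxy}diphenylsilane, via Grignard reagent 4 (not isolated)
Conditions: 3, Mg, THF, 40 °C; then 2, Li2CuCl4 (5 mol %), N-methylpyrrolidone, THF, 0 °C → rt
Reagents that add atoms: none
Why: Copper-catalysed cross-coupling of an alkyl Grignard reagent with a primary alkyl bromide forms the C(sp3)–C(sp3) bond at the CH2Br carbon, one atom away from the stereocentre, which is therefore not touched.

**Step 3**
Reactants: 5 (R)-tert-butyl{[2-methyl-7-(trimethylsilyl)hept-6-yn-1-yl]oxy}diphenylsilane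
Product: 6 (R)-tert-butyl[(2-methylhept-6-yn-1-yl)oxy]diphenylsilane
Conditions: K2CO3, MeOH–THF, rt
Reagents that add atoms: none
Why: Methoxide-induced protodesilylation of the alkynylsilane cleaves only the C(sp)–Si bond, while the hindered O–Si bond of the TBDPS ether is stable to carbonate in methanol.

**Step 4**
Reactants: 6 (R)-tert-butyl[(2-methylhept-6-yn-1-yl)oxy]diphenylsilane
Product: 8 (R,E)-tert-butyl[(7-iodo-2,6-dimethylhept-6-en-1-yl)oxy]diphenylsilane, via alkenylalane 7 (not isolated)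
Conditions: AlMe3 (2.5 equiv), Cp2ZrCl2 (0.25 equiv), CH2Cl2, 0 °C → rt; then I2, THF, −30 → 0 °C
Reagents that add atoms: trimethylaluminium, C[Al](C)C; iodine, II
Why: Zirconium-catalysed methylalumination of the terminal alkyne (Negishi carboalumination) adds methyl and aluminium syn with aluminium on the terminal carbon, and iodinolysis of the C–Al bond with retention gives the (E)-iodoalkene.

**Step 5**
Reactants: 8 (R,E)-tert-butyl[(7-iodo-2,6-dimethylhept-6-en-1-yl)oxy]diphenylsilane, 9 (3-cyanopropyl)zinc bromide (THF solution)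
Product: 10 (R,E)-11-[(tert-butyldiphenylsilyl)oxy]-6,10-dimethylundec-5-enenitrile
Conditions: Pd(PPh3)4 (5 mol %), THF, rt → 45 °C
Reagents that add atoms: none
Why: In this Negishi coupling, oxidative addition of the alkenyl iodide to zerovalent palladium, transmetalation from the alkylzinc bromide and reductive elimination proceed with retention of the alkene geometry, and the organozinc reagent tolerates the nitrile.

**Step 6**
Reactants: 10 (R,E)-11-[(tert-butyldiphenylsilyl)oxy]-6,10-dimethylundec-5-enenitrile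
Product: 11 4-[(2R,3R)-3-{(R)-5-[(tert-butyldiphenylsilyl)oxy]-4-methylpentyl}-3-methyloxiran-2-yl]butanenitrile
Conditions: D-fructose-derived Shi ketone (0.3 equiv), Oxone (2KHSO5·KHSO4·K2SO4), K2CO3, Bu4NHSO4, MeCN–CH2(OMe)2, aq. Na2B4O7 buffer (pH 10.5), 0 °C
Reagents that add atoms: potassium peroxymonosulfate (the oxidant in Oxone), [K+].[O-]S(=O)(=O)OO
Why: In the Shi epoxidation the chiral dioxirane formed from the fructose-derived ketone transfers oxygen to the electron-rich (E)-trisubstituted alkene through a spiro transition state on the face that gives the (2R,3R)-oxirane, so both new stereocentres are set by the catalyst.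

**Step 7**
Reactants: 11 4-[(2R,3R)-3-{(R)-5-[(tert-butyldiphenylsilyl)oxy]-4-methylpentyl}-3-methyloxiran-2-yl]butanenitrile
Product: 12 (5R,6S,10R)-11-[(tert-butyldiphenylsilyl)oxy]-5,6-dihydroxy-6,10-dimethylundecanenitrile
Conditions: HClO4 (5 mol %), THF–H2O (3:1), 0 °C
Reagents that add atoms: water, O
Why: In this acid-catalysed hydration of a trisubstituted epoxide, water attacks the protonated oxirane at the tertiary carbon C2 from the rear (borderline SN2, inversion at C2) while the C3–O bond stays, so the anti-diol with (S)-C2 and (R)-C3 should result.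

**Step 8**
Reactants: 12 (5R,6S,10R)-11-[(tert-butyldiphenylsilyl)oxy]-5,6-dihydroxy-6,10-dimethylundecanenitrile
Product: 13 4-[(4R,5S)-5-{(R)-5-[(tert-butyldiphenylsilyl)oxy]-4-methylpentyl}-2,2,5-trimethyl-1,3-dioxolan-4-yl]butanenitrile
Conditions: Me2C(OMe)2, camphorsulfonic acid (cat.), CH2Cl2, rt
Reagents that add atoms: 2,2-dimethoxypropane, COC(C)(C)OC
Why: Acid-catalysed transketalisation gives the isopropylidene ketal of the vicinal diol, which keeps both hydroxyls away from the aldehyde that is made next.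

**Step 9**
Reactants: 13 4-[(4R,5S)-5-{(R)-5-[(tert-butyldiphenylsilyl)oxy]-4-methylpentyl}-2,2,5-trimethyl-1,3-dioxolan-4-yl]butanenitrile
Product: 15 4-[(4R,5S)-5-{(R)-5-[(tert-butyldiphenylsilyl)oxy]-4-methylpentyl}-2,2,5-trimethyl-1,3-dioxolan-4-yl]butanal, via aluminium aldimine 14 (not isolated)
Conditions: i-Bu2AlH (1.3 equiv), toluene, −78 °C; then aq. tartaric acid, 0 °C
Reagents that add atoms: water, O
Why: Partial reduction of the nitrile with i-Bu2AlH stops at the N-aluminoimine at −78 °C, which is hydrolysed to the aldehyde on the mildly acidic work-up, while the ketal and the silyl ether do not react.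

**Step 10**
Reactants: 15 4-[(4R,5S)-5-{(R)-5-[(tert-butyldiphenylsilyl)oxy]-4-methylpentyl}-2,2,5-trimethyl-1,3-dioxolan-4-yl]butanal, 16 (tert-butyldimethylsilyloxy)acetaldehyde
Product: 17 (E)-4-[(tert-butyldimethylsilyl)oxy]-2-{2-[(4R,5S)-5-{(R)-5-[(tert-butyldiphenylsilyl)oxy]-4-methylpentyl}-2,2,5-trimethyl-1,3-dioxolan-4-yl]ethyl}but-2-enal
Conditions: 16 (3 equiv), pyrrolidine (0.2 equiv), PhCO2H (0.2 equiv), CH2Cl2, rt, slow addition of 15
Reagents that add atoms: none
Why: In this amine-catalysed cross-aldol condensation the enamine of the unhindered alkyl aldehyde 15 (kept at low concentration) adds to the more electrophilic α-silyloxy aldehyde 16, and elimination gives the 2-alkyl enal in its thermodynamically preferred (E) form, with CHO trans to CH2OSi.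

**Step 11**
Reactants: 17 (E)-4-[(tert-butyldimethylsilyl)oxy]-2-{2-[(4R,5S)-5-{(R)-5-[(tert-butyldiphenylsilyl)oxy]-4-methylpentyl}-2,2,5-trimethyl-1,3-dioxolan-4-yl]ethyl}but-2-enal
Product: 20 (1R,5R,7S,E)-4-{2-[(tert-butyldimethylsilyl)oxy]ethylidene}-7-{(R)-5-[(tert-butyldiphenylsilyl)oxy]-4-methylpentyl}-7-methyl-6,8-dioxabicyclo[3.2.1]octane, via dihydroxy enal 18 (not isolated), via lactol 19 (not isolated)
Conditions: PPTS (0.3 equiv), H2O (2 equiv), toluene, 80 °C, acetone distilled out; then 4 Å molecular sieves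
Reagents that add atoms: none
Why: The acid first exchanges the isopropylidene ketal for water and frees diol 18; O3 then adds to the protonated aldehyde carbon C7 to give lactol 19, which loses water to the ring oxocarbenium ion conjugated with C6=C8, and O1 adds to C7 of this ion. The closest known reaction type is the acid-catalysed intramolecular acetalisation of dihydroxy carbonyl compounds to 6,8-dioxabicyclo[3.2.1]octanes. The tetrahydropyran (O3, C3, C4, C5, C6, C7) closes by 6-exo-trig addition to the carbonyl, and the dioxolane (O1, C2, C3, O3, C7) by a formally 5-endo-trig but freely reversible capture of the oxocarbenium ion, the same C7–O1 bond completing the seven-membered O1–C7 ring of the target. The one new stereocentre, C7, is fixed by the bicycle itself, because O1 and O3 are held on C2 and C3 and can bridge C7 from one side only, so its configuration follows from C3 (it is lost again in step 12). The step needs 1,2-addition at C7 instead of oxa-Michael addition at C8, retention of the (E) geometry and survival of the allylic TBS ether; every event is reversible and the strain-free bicyclic acetal is the thermodynamic sink, the enal double bond never has to rotate, and the weak pyridinium acid in a solvent without alcohol should solvolyse the silyl ether only slowly.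

**Step 12**
Reactants: 20 (1R,5R,7S,E)-4-{2-[(tert-butyldimethylsilyl)oxy]ethylidene}-7-{(R)-5-[(tert-butyldiphenylsilyl)oxy]-4-methylpentyl}-7-methyl-6,8-dioxabicyclo[3.2.1]octane
Product: 21 (2S,3R,E)-6-{2-[(tert-butyldimethylsilyl)oxy]ethylidene}-2-{(R)-5-[(tert-butyldiphenylsilyl)oxy]-4-methylpentyl}-2-methyloxepan-3-ol
Conditions: i-Bu2AlH (4 equiv), CH2Cl2, −78 → 0 °C; then aq. KNaC4H4O6
Reagents that add atoms: none
Why: In this reductive cleavage of a bicyclic acetal by an aluminium hydride, i-Bu2AlH should bind the less hindered acetal oxygen O3 (O1 is shielded by the fully substituted C2), the C7–O3 bond ionises to the allyl-stabilised oxocarbenium ion O1=C7, and hydride is delivered to C7 from the O3-bound alane, which leaves the oxepane with a free C3 hydroxyl and an unchanged (E)-alkene.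

**Step 13**
Reactants: 21 (2S,3R,E)-6-{2-[(tert-butyldimethylsilyl)oxy]ethylidene}-2-{(R)-5-[(tert-butyldiphenylsilyl)oxy]-4-methylpentyl}-2-methyloxepan-3-ol
Product: 22 (2S,3R,E)-2-{(R)-5-[(tert-butyldiphenylsilyl)oxy]-4-methylpentyl}-6-(2-hydroxyethylidene)-2-methyloxepan-3-ol
Conditions: PPTS (0.3 equiv), EtOH, rt → 40 °C
Reagents that add atoms: none
Why: Acid-catalysed ethanolysis of silyl ethers removes the primary TBS ether far faster than the bulkier TBDPS ether, so only the allylic hydroxyl is freed.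

**Step 14**
Reactants: 22 (2S,3R,E)-2-{(R)-5-[(tert-butyldiphenylsilyl)oxy]-4-methylpentyl}-6-(2-hydroxyethylidene)-2-methyloxepan-3-ol
Product: 23 (2S,3R,E)-6-(2-acetoxyethylidene)-2-{(R)-5-[(tert-butyldiphenylsilyl)oxy]-4-methylpentyl}-2-methyloxepan-3-yl acetate
Conditions: Ac2O, pyridine, DMAP (cat.), CH2Cl2, rt
Reagents that add atoms: acetic anhydride, CC(=O)OC(C)=O
Why: DMAP-catalysed acylation esterifies the primary allylic and the hindered secondary hydroxyl alike and so installs both acetates of the target.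

**Step 15**
Reactants: 23 (2S,3R,E)-6-(2-acetoxyethylidene)-2-{(R)-5-[(tert-butyldiphenylsilyl)oxy]-4-methylpentyl}-2-methyloxepan-3-yl acetate
Product: 24 (2S,3R,E)-6-(2-acetoxyethylidene)-2-[(R)-5-hydroxy-4-methylpentyl]-2-methyloxepan-3-yl acetate
Conditions: HF·pyridine, pyridine, THF, 0 °C → rt
Reagents that add atoms: none
Why: Fluoride-mediated Si–O cleavage with pyridine-buffered HF removes the TBDPS ether without hydrolysing or migrating the acetates and without touching the allylic ether.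

**Step 16**
Reactants: 24 (2S,3R,E)-6-(2-acetoxyethylidene)-2-[(R)-5-hydroxy-4-methylpentyl]-2-methyloxepan-3-yl acetate
Product: 25 (2S,3R,E)-6-(2-acetoxyethylidene)-2-methyl-2-[(R)-4-methyl-5-oxopentyl]oxepan-3-yl acetate
Conditions: Dess–Martin periodinane, NaHCO3, CH2Cl2, 0 °C → rt
Reagents that add atoms: none
Why: Dess–Martin oxidation under bicarbonate buffer converts the primary alcohol into the aldehyde under neutral conditions, so the adjacent stereocentre should not epimerise.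

**Step 17**
Reactants: 26 2,3-dimethylbut-1-ene
Product: 28 4,4,5,5-tetramethyl-2-(3-methyl-2-methylidenebutyl)-1,3,2-dioxaborolane, via allylpotassium 27 (not isolated)
Conditions: n-BuLi, t-BuOK, THF–hexane, −78 → −50 °C; then i-PrOB(pin), −78 °C → rt; aq. NH4Cl
Reagents that add atoms: 2-isopropoxy-4,4,5,5-tetramethyl-1,3,2-dioxaborolane, CC(C)OB1OC(C)(C)C(C)(C)O1
Why: Allylic metalation with the n-BuLi/t-BuOK superbase takes a proton from the methyl group (the primary allylic position), and the symmetric 2-isopropylallyl anion is borylated by the isopropoxyboronate to give the allylboronate.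

**Step 18**
Reactants: 25 (2S,3R,E)-6-(2-acetoxyethylidene)-2-methyl-2-[(R)-4-methyl-5-oxopentyl]oxepan-3-yl acetate, 28 4,4,5,5-tetramethyl-2-(3-methyl-2-methylidenebutyl)-1,3,2-dioxaborolane
Product: 30 (2S,3R,E)-6-(2-acetoxyethylidene)-2-[(4R)-5-hydroxy-4,8-dimethyl-7-methylidenenonyl]-2-methyloxepan-3-yl acetate, via borate ester 29 (not isolated)
Conditions: 28 (2 equiv), toluene (2 M), rt → 40 °C; then aq. NaHCO3
Reagents that add atoms: none
Why: Allylboration of the aldehyde through a six-membered cyclic transition state transfers the 2-isopropylallyl group with allylic transposition (degenerate here) without acid or base, so the acetates and the α-stereocentre are spared; the new carbinol centre is not controlled and is removed in step 19.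

**Step 19**
Reactants: 30 (2S,3R,E)-6-(2-acetoxyethylidene)-2-[(4R)-5-hydroxy-4,8-dimethyl-7-methylidenenonyl]-2-methyloxepan-3-yl acetate
Product: 31 (2S,3R,E)-6-(2-acetoxyethylidene)-2-[(R)-4,8-dimethyl-7-methylidene-5-oxononyl]-2-methyloxepan-3-yl acetate
Conditions: Dess–Martin periodinane, NaHCO3, CH2Cl2, 0 °C
Reagents that add atoms: none
Why: Dess–Martin oxidation under bicarbonate buffer should give the β,γ-unsaturated ketone without migration of the 1,1-disubstituted alkene into conjugation and without epimerisation of the α-methyl centre.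

**Compound list**
1 | (S)-3-bromo-2-methylpropan-1-ol | OC[C@H](C)CBr | starting material
2 | (S)-(3-bromo-2-methylpropoxy)(tert-butyl)diphenylsilane | CC(C)(C)[Si](c1ccccc1)(c1ccccc1)OC[C@H](C)CBr | intermediate
3 | (4-bromobut-1-yn-1-yl)trimethylsilane | C[Si](C)(C)C#CCCBr | starting material
4 | [4-(trimethylsilyl)but-3-yn-1-yl]magnesium bromide | C[Si](C)(C)C#CCC[Mg]Br | intermediate
5 | (R)-tert-butyl{[2-methyl-7-(trimethylsilyl)hept-6-yn-1-yl]oxy}diphenylsilane | CC(C)(C)[Si](c1ccccc1)(c1ccccc1)OC[C@H](C)CCCC#C[Si](C)(C)C | intermediate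
6 | (R)-tert-butyl[(2-methylhept-6-yn-1-yl)oxy]diphenylsilane | CC(C)(C)[Si](c1ccccc1)(c1ccccc1)OC[C@H](C)CCCC#C | intermediate
7 | (R,E)-{7-[(tert-butyldiphenylsilyl)oxy]-2,6-dimethylhept-1-en-1-yl}dimethylalane | CC(C)(C)[Si](c1ccccc1)(c1ccccc1)OC[C@H](C)CCC/C(C)=C/[Al](C)C | intermediate
8 | (R,E)-tert-butyl[(7-iodo-2,6-dimethylhept-6-en-1-yl)oxy]diphenylsilane | CC(C)(C)[Si](c1ccccc1)(c1ccccc1)OC[C@H](C)CCC/C(C)=C/I | intermediate
9 | (3-cyanopropyl)zinc bromide | N#CCCC[Zn]Br | starting material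
10 | (R,E)-11-[(tert-butyldiphenylsilyl)oxy]-6,10-dimethylundec-5-enenitrile | CC(C)(C)[Si](c1ccccc1)(c1ccccc1)OC[C@H](C)CCC/C(C)=C/CCCC#N | intermediate
11 | 4-[(2R,3R)-3-{(R)-5-[(tert-butyldiphenylsilyl)oxy]-4-methylpentyl}-3-methyloxiran-2-yl]butanenitrile | CC(C)(C)[Si](c1ccccc1)(c1ccccc1)OC[C@H](C)CCC[C@@]1(C)O[C@@H]1CCCC#N | intermediate
12 | (5R,6S,10R)-11-[(tert-butyldiphenylsilyl)oxy]-5,6-dihydroxy-6,10-dimethylundecanenitrile | CC(C)(C)[Si](c1ccccc1)(c1ccccc1)OC[C@H](C)CCC[C@](C)(O)[C@H](O)CCCC#N | intermediate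
13 | 4-[(4R,5S)-5-{(R)-5-[(tert-butyldiphenylsilyl)oxy]-4-methylpentyl}-2,2,5-trimethyl-1,3-dioxolan-4-yl]butanenitrile | CC(C)(C)[Si](c1ccccc1)(c1ccccc1)OC[C@H](C)CCC[C@]1(C)OC(C)(C)O[C@@H]1CCCC#N | intermediate
14 | N-(diisobutylalumanyl)-4-[(4R,5S)-5-{(R)-5-[(tert-butyldiphenylsilyl)oxy]-4-methylpentyl}-2,2,5-trimethyl-1,3-dioxolan-4-yl]butan-1-imine | CC(C)(C)[Si](c1ccccc1)(c1ccccc1)OC[C@H](C)CCC[C@]1(C)OC(C)(C)O[C@@H]1CCCC=N[Al](CC(C)C)CC(C)C | intermediate
15 | 4-[(4R,5S)-5-{(R)-5-[(tert-butyldiphenylsilyl)oxy]-4-methylpentyl}-2,2,5-trimethyl-1,3-dioxolan-4-yl]butanal | CC(C)(C)[Si](c1ccccc1)(c1ccccc1)OC[C@H](C)CCC[C@]1(C)OC(C)(C)O[C@@H]1CCCC=O | intermediate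
16 | (tert-butyldimethylsilyloxy)acetaldehyde | CC(C)(C)[Si](C)(C)OCC=O | starting material
17 | (E)-4-[(tert-butyldimethylsilyl)oxy]-2-{2-[(4R,5S)-5-{(R)-5-[(tert-butyldiphenylsilyl)oxy]-4-methylpentyl}-2,2,5-trimethyl-1,3-dioxolan-4-yl]ethyl}but-2-enal | CC(C)(C)[Si](c1ccccc1)(c1ccccc1)OC[C@H](C)CCC[C@]1(C)OC(C)(C)O[C@@H]1CC/C(C=O)=C\CO[Si](C)(C)C(C)(C)C | intermediate
18 | (E)-4-[(tert-butyldimethylsilyl)oxy]-2-{(3R,4S,8R)-9-[(tert-butyldiphenylsilyl)oxy]-3,4-dihydroxy-4,8-dimethylnonyl}but-2-enal | CC(C)(C)[Si](c1ccccc1)(c1ccccc1)OC[C@H](C)CCC[C@](C)(O)[C@H](O)CC/C(C=O)=C\CO[Si](C)(C)C(C)(C)C | intermediate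
19 | (6R,E)-3-{2-[(tert-butyldimethylsilyl)oxy]ethylidene}-6-{(2S,6R)-7-[(tert-butyldiphenylsilyl)oxy]-2-hydroxy-6-methylheptan-2-yl}tetrahydro-2H-pyran-2-ol (both anomers) | CC(C)(C)[Si](c1ccccc1)(c1ccccc1)OC[C@H](C)CCC[C@](C)(O)[C@H]1CC/C(=C\CO[Si](C)(C)C(C)(C)C)C(O)O1 | intermediate
20 | (1R,5R,7S,E)-4-{2-[(tert-butyldimethylsilyl)oxy]ethylidene}-7-{(R)-5-[(tert-butyldiphenylsilyl)oxy]-4-methylpentyl}-7-methyl-6,8-dioxabicyclo[3.2.1]octane | CC(C)(C)[Si](c1ccccc1)(c1ccccc1)OC[C@H](C)CCC[C@]1(C)O[C@H]2O[C@@H]1CC/C2=C\CO[Si](C)(C)C(C)(C)C | intermediate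
21 | (2S,3R,E)-6-{2-[(tert-butyldimethylsilyl)oxy]ethylidene}-2-{(R)-5-[(tert-butyldiphenylsilyl)oxy]-4-methylpentyl}-2-methyloxepan-3-ol | CC(C)(C)[Si](c1ccccc1)(c1ccccc1)OC[C@H](C)CCC[C@]1(C)OC/C(=C/CO[Si](C)(C)C(C)(C)C)CC[C@H]1O | intermediate
22 | (2S,3R,E)-2-{(R)-5-[(tert-butyldiphenylsilyl)oxy]-4-methylpentyl}-6-(2-hydroxyethylidene)-2-methyloxepan-3-ol | CC(C)(C)[Si](c1ccccc1)(c1ccccc1)OC[C@H](C)CCC[C@]1(C)OC/C(=C/CO)CC[C@H]1O | intermediate
23 | (2S,3R,E)-6-(2-acetoxyethylidene)-2-{(R)-5-[(tert-butyldiphenylsilyl)oxy]-4-methylpentyl}-2-methyloxepan-3-yl acetate | CC(C)(C)[Si](c1ccccc1)(c1ccccc1)OC[C@H](C)CCC[C@]1(C)OC/C(=C/COC(C)=O)CC[C@H]1OC(C)=O | intermediate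
24 | (2S,3R,E)-6-(2-acetoxyethylidene)-2-[(R)-5-hydroxy-4-methylpentyl]-2-methyloxepan-3-yl acetate | OC[C@H](C)CCC[C@]1(C)OC/C(=C/COC(C)=O)CC[C@H]1OC(C)=O | intermediate
25 | (2S,3R,E)-6-(2-acetoxyethylidene)-2-methyl-2-[(R)-4-methyl-5-oxopentyl]oxepan-3-yl acetate | O=C[C@H](C)CCC[C@]1(C)OC/C(=C/COC(C)=O)CC[C@H]1OC(C)=O | intermediate
26 | 2,3-dimethylbut-1-ene | C=C(C)C(C)C | starting material
27 | (3-methyl-2-methylidenebutyl)potassium | C=C(C[K])C(C)C | intermediate
28 | 4,4,5,5-tetramethyl-2-(3-methyl-2-methylidenebutyl)-1,3,2-dioxaborolane | C=C(CB1OC(C)(C)C(C)(C)O1)C(C)C | intermediate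
29 | (2S,3R,E)-6-(2-acetoxyethylidene)-2-{(4R)-4,8-dimethyl-7-methylidene-5-[(4,4,5,5-tetramethyl-1,3,2-dioxaborolan-2-yl)oxy]nonyl}-2-methyloxepan-3-yl acetate (both C5′ epimers) | C=C(CC(OB1OC(C)(C)C(C)(C)O1)[C@H](C)CCC[C@]1(C)OC/C(=C/COC(C)=O)CC[C@H]1OC(C)=O)C(C)C | intermediate
30 | (2S,3R,E)-6-(2-acetoxyethylidene)-2-[(4R)-5-hydroxy-4,8-dimethyl-7-methylidenenonyl]-2-methyloxepan-3-yl acetate (both C5′ epimers) | C=C(CC(O)[C@H](C)CCC[C@]1(C)OC/C(=C/COC(C)=O)CC[C@H]1OC(C)=O)C(C)C | intermediate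
31 | (2S,3R,E)-6-(2-acetoxyethylidene)-2-[(R)-4,8-dimethyl-7-methylidene-5-oxononyl]-2-methyloxepan-3-yl acetate | C=C(CC(=O)[C@H](C)CCC[C@]1(C)OC/C(=C/COC(C)=O)CC[C@H]1OC(C)=O)C(C)C | target

**Totals**
Total step count: 19. Longest linear sequence: 18 steps (steps 1–16, 18 and 19, from compound 1); step 17 is a one-step side branch.

**Steps most likely to fail**

1. Step 12 (reductive cut of the acetal). Aluminium may also bind O1, or the acetal may ionise toward the six-membered oxocarbenium ion, so that hydride cuts C7–O1 and a tetrahydropyran with a free tertiary hydroxyl forms instead of the oxepane; hydride delivery at C8 with allylic shift is a smaller risk. Fallback (no acetal at all: the O1–C7 bond is made by Williamson etherification while O3 is blocked): it sets out from diol 12 and returns at diol 22. TESCl and imidazole in CH2Cl2 should silylate only the secondary hydroxyl and give (5R,6S,10R)-11-[(tert-butyldiphenylsilyl)oxy]-6-hydroxy-6,10-dimethyl-5-[(triethylsilyl)oxy]undecanenitrile F1. i-Bu2AlH at −78 °C with tartaric acid work-up gives (5R,6S,10R)-11-[(tert-butyldiphenylsilyl)oxy]-6-hydroxy-6,10-dimethyl-5-[(triethylsilyl)oxy]undecanal F2. Condensation with 16 as in step 10 gives (E)-4-[(tert-butyldimethylsilyl)oxy]-2-{(3R,4S,8R)-9-[(tert-butyldiphenylsilyl)oxy]-4-hydroxy-4,8-dimethyl-3-[(triethylsilyl)oxy]nonyl}but-2-enal F3. Luche reduction (NaBH4, CeCl3·7H2O, MeOH, 0 °C) gives (E)-4-[(tert-butyldimethylsilyl)oxy]-2-{(3R,4S,8R)-9-[(tert-butyldiphenylsilyl)oxy]-4-hydroxy-4,8-dimethyl-3-[(triethylsilyl)oxy]nonyl}but-2-en-1-ol F4. N-Chlorosuccinimide and Me2S in CH2Cl2 convert the primary allylic hydroxyl into the chloride, (E)-tert-butyl({4-chloro-3-[(3R,4S,8R)-9-[(tert-butyldiphenylsilyl)oxy]-4-hydroxy-4,8-dimethyl-3-[(triethylsilyl)oxy]nonyl]but-2-en-1-yl}oxy)dimethylsilane F5. KN(SiMe3)2 in THF at 0 °C lets the tertiary alkoxide displace the chloride (7-exo-tet) and gives (2S,3R,E)-6-{2-[(tert-butyldimethylsilyl)oxy]ethylidene}-2-{(R)-5-[(tert-butyldiphenylsilyl)oxy]-4-methylpentyl}-2-methyl-3-[(triethylsilyl)oxy]oxepane F6. PPTS in EtOH then removes the triethylsilyl and the TBS ether together and gives 22.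

2. Step 10 (cross-aldol condensation). Self-condensation of 16, the wrong aldehyde acting as the enamine donor, and deconjugation of the product by γ-deprotonation can all erode the cross product. Fallback (donor and acceptor roles fixed by a preformed enol silane; Mukaiyama aldol addition, then elimination): it sets out from aldehyde 15 and returns at enal 17. TMSCl, NaI and Et3N in MeCN give the enol silane {[4-((4R,5S)-5-{(R)-5-[(tert-butyldiphenylsilyl)oxy]-4-methylpentyl}-2,2,5-trimethyl-1,3-dioxolan-4-yl)but-1-en-1-yl]oxy}trimethylsilane F7. BF3·OEt2 and 16 in CH2Cl2 at −78 °C give the aldol 4-[(tert-butyldimethylsilyl)oxy]-2-{2-[(4R,5S)-5-{(R)-5-[(tert-butyldiphenylsilyl)oxy]-4-methylpentyl}-2,2,5-trimethyl-1,3-dioxolan-4-yl]ethyl}-3-hydroxybutanal F8. MsCl and Et3N at 0 °C → rt form its methanesulfonate, 1-[(tert-butyldimethylsilyl)oxy]-3-formyl-5-[(4R,5S)-5-{(R)-5-[(tert-butyldiphenylsilyl)oxy]-4-methylpentyl}-2,2,5-trimethyl-1,3-dioxolan-4-yl]pentan-2-yl methanesulfonate F9, which eliminates in the same flask (E1cB) to the (E)-enal 17.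

3. Step 11 (key step). The acid needed to open the hindered acetonide may also solvolyse the allylic TBS ether, and the acetal exchange may stall if acetone is not removed. Loss of the TBS ether alone would not be fatal, since the desilylated acetal would give 22 directly in step 12. Fallback (the precursor is released from a diol mask that leaves under far milder conditions than the TBS ether): it sets out from diol 12 and returns at acetal 20. Me3SiOTf and Et3N in CH2Cl2 give (5R,6S,10R)-11-[(tert-butyldiphenylsilyl)oxy]-6,10-dimethyl-5,6-bis[(trimethylsilyl)oxy]undecanenitrile F10. i-Bu2AlH at −78 °C with a neutral tartrate work-up gives (5R,6S,10R)-11-[(tert-butyldiphenylsilyl)oxy]-6,10-dimethyl-5,6-bis[(trimethylsilyl)oxy]undecanal F11. Condensation with 16 as in step 10 gives (E)-4-[(tert-butyldimethylsilyl)oxy]-2-{(3R,4S,8R)-9-[(tert-butyldiphenylsilyl)oxy]-4,8-dimethyl-3,4-bis[(trimethylsilyl)oxy]nonyl}but-2-enal F12. Citric acid in MeOH at 0 °C removes only the two trimethylsilyl groups and frees 18 (in equilibrium with 19), and PPTS with 4 Å molecular sieves in CH2Cl2 then closes the bicycle to 20.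

**Further compounds**
F1 | step 12 | (5R,6S,10R)-11-[(tert-butyldiphenylsilyl)oxy]-6-hydroxy-6,10-dimethyl-5-[(triethylsilyl)oxy]undecanenitrile | CC(C)(C)[Si](c1ccccc1)(c1ccccc1)OC[C@H](C)CCC[C@](C)(O)[C@H](O[Si](CC)(CC)CC)CCCC#N
F2 | step 12 | (5R,6S,10R)-11-[(tert-butyldiphenylsilyl)oxy]-6-hydroxy-6,10-dimethyl-5-[(triethylsilyl)oxy]undecanal | CC(C)(C)[Si](c1ccccc1)(c1ccccc1)OC[C@H](C)CCC[C@](C)(O)[C@H](O[Si](CC)(CC)CC)CCCC=O
F3 | step 12 | (E)-4-[(tert-butyldimethylsilyl)oxy]-2-{(3R,4S,8R)-9-[(tert-butyldiphenylsilyl)oxy]-4-hydroxy-4,8-dimethyl-3-[(triethylsilyl)oxy]nonyl}but-2-enal | CC(C)(C)[Si](c1ccccc1)(c1ccccc1)OC[C@H](C)CCC[C@](C)(O)[C@H](O[Si](CC)(CC)CC)CC/C(C=O)=C\CO[Si](C)(C)C(C)(C)C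
F4 | step 12 | (E)-4-[(tert-butyldimethylsilyl)oxy]-2-{(3R,4S,8R)-9-[(tert-butyldiphenylsilyl)oxy]-4-hydroxy-4,8-dimethyl-3-[(triethylsilyl)oxy]nonyl}but-2-en-1-ol | CC(C)(C)[Si](c1ccccc1)(c1ccccc1)OC[C@H](C)CCC[C@](C)(O)[C@H](O[Si](CC)(CC)CC)CC/C(CO)=C\CO[Si](C)(C)C(C)(C)C
F5 | step 12 | (E)-tert-butyl({4-chloro-3-[(3R,4S,8R)-9-[(tert-butyldiphenylsilyl)oxy]-4-hydroxy-4,8-dimethyl-3-[(triethylsilyl)oxy]nonyl]but-2-en-1-yl}oxy)dimethylsilane | CC(C)(C)[Si](c1ccccc1)(c1ccccc1)OC[C@H](C)CCC[C@](C)(O)[C@H](O[Si](CC)(CC)CC)CC/C(CCl)=C\CO[Si](C)(C)C(C)(C)C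
F6 | step 12 | (2S,3R,E)-6-{2-[(tert-butyldimethylsilyl)oxy]ethylidene}-2-{(R)-5-[(tert-butyldiphenylsilyl)oxy]-4-methylpentyl}-2-methyl-3-[(triethylsilyl)oxy]oxepane | CC(C)(C)[Si](c1ccccc1)(c1ccccc1)OC[C@H](C)CCC[C@]1(C)OC/C(=C/CO[Si](C)(C)C(C)(C)C)CC[C@H]1O[Si](CC)(CC)CC
F7 | step 10 | {[4-((4R,5S)-5-{(R)-5-[(tert-butyldiphenylsilyl)oxy]-4-methylpentyl}-2,2,5-trimethyl-1,3-dioxolan-4-yl)but-1-en-1-yl]oxy}trimethylsilane (E/Z mixture) | CC(C)(C)[Si](c1ccccc1)(c1ccccc1)OC[C@H](C)CCC[C@]1(C)OC(C)(C)O[C@@H]1CCC=CO[Si](C)(C)C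
F8 | step 10 | 4-[(tert-butyldimethylsilyl)oxy]-2-{2-[(4R,5S)-5-{(R)-5-[(tert-butyldiphenylsilyl)oxy]-4-methylpentyl}-2,2,5-trimethyl-1,3-dioxolan-4-yl]ethyl}-3-hydroxybutanal (diastereomers at C2 and C3) | CC(C)(C)[Si](c1ccccc1)(c1ccccc1)OC[C@H](C)CCC[C@]1(C)OC(C)(C)O[C@@H]1CCC(C=O)C(O)CO[Si](C)(C)C(C)(C)C
F9 | step 10 | 1-[(tert-butyldimethylsilyl)oxy]-3-formyl-5-[(4R,5S)-5-{(R)-5-[(tert-butyldiphenylsilyl)oxy]-4-methylpentyl}-2,2,5-trimethyl-1,3-dioxolan-4-yl]pentan-2-yl methanesulfonate | CC(C)(C)[Si](c1ccccc1)(c1ccccc1)OC[C@H](C)CCC[C@]1(C)OC(C)(C)O[C@@H]1CCC(C=O)C(OS(C)(=O)=O)CO[Si](C)(C)C(C)(C)C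
F10 | step 11 | (5R,6S,10R)-11-[(tert-butyldiphenylsilyl)oxy]-6,10-dimethyl-5,6-bis[(trimethylsilyl)oxy]undecanenitrile | CC(C)(C)[Si](c1ccccc1)(c1ccccc1)OC[C@H](C)CCC[C@](C)(O[Si](C)(C)C)[C@H](O[Si](C)(C)C)CCCC#N
F11 | step 11 | (5R,6S,10R)-11-[(tert-butyldiphenylsilyl)oxy]-6,10-dimethyl-5,6-bis[(trimethylsilyl)oxy]undecanal | CC(C)(C)[Si](c1ccccc1)(c1ccccc1)OC[C@H](C)CCC[C@](C)(O[Si](C)(C)C)[C@H](O[Si](C)(C)C)CCCC=O
F12 | step 11 | (E)-4-[(tert-butyldimethylsilyl)oxy]-2-{(3R,4S,8R)-9-[(tert-butyldiphenylsilyl)oxy]-4,8-dimethyl-3,4-bis[(trimethylsilyl)oxy]nonyl}but-2-enal | CC(C)(C)[Si](c1ccccc1)(c1ccccc1)OC[C@H](C)CCC[C@](C)(O[Si](C)(C)C)[C@H](O[Si](C)(C)C)CC/C(C=O)=C\CO[Si](C)(C)C(C)(C)C
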